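**Strategy.** Eremophilane numbering is used. Everything rests on cutting the ring-fusion bond C5–C10, across which the C3 and C9 oxygens are 1,5-related and C5 is the methyl-bearing quaternary carbon. An anionic oxy-Cope rearrangement forms this bond: the (S)-carvone-derived cyclohexenol ring (C3, C4, C5, C6, C7, C8) opens at C3–C8 while ring B (C5 to C10) closes, passing chirality from C8 to C5 and releasing the C3 ketone beside a regiodefined C8=C9 silyl enol ether. The precursor is a carvone-derived 1,2,3-trimethylcyclohex-2-en-1-ol carrying a 1-silyloxyalkenyl arm at C8; ring A follows by intramolecular Michael addition.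

Key step: step 7

Remark: all intermediates carry eremophilane atom numbers (ring A: C1–C5, C10; ring B: C5–C10; C11–C13 isopropenyl; C14 on C5; C15 on C4). α is the face opposite the C5 methyl. (Z)-Hex-2-enoic acid is prepared rather than assumed to be purchasable.

Step 1
Reactants: 1 (S)-(+)-carvone
Product: 2 (5S)-1,2-dimethyl-5-(prop-1-en-2-yl)cyclohex-2-en-1-ol (both C1 epimers)
Conditions: MeLi, Et2O, −78 °C to 0 °C; H2O
Reagents that add atoms: methyllithium, [Li]C
Why: 1,2-addition of the hard organolithium to the enone carbonyl gives the tertiary allylic alcohol and brings in C14; the new carbinol centre is destroyed in step 2, so its configuration does not matter.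

Step 2
Reactants: 2 (5S)-1,2-dimethyl-5-(prop-1-en-2-yl)cyclohex-2-en-1-ol
Product: 3 (5R)-2,3-dimethyl-5-(prop-1-en-2-yl)cyclohex-2-en-1-one
Conditions: pyridinium chlorochromate (C5H5NH)[CrO3Cl], CH2Cl2, rt
Reagents that add atoms: none
Why: Babler–Dauben oxidative 1,3-transposition of the tertiary allylic alcohol gives the tetrasubstituted enone; the stereocentre is untouched and its descriptor changes only because the two ring arms exchange priority.

Step 3
Reactants: 3 (5R)-2,3-dimethyl-5-(prop-1-en-2-yl)cyclohex-2-en-1-one; 4 methional [3-(methylsulfanyl)propanal]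
Product: 6 (5R,6R)-6-[1-hydroxy-3-(methylsulfanyl)propyl]-2,3-dimethyl-5-(prop-1-en-2-yl)cyclohex-2-en-1-one (carbinol epimers), via lithium enolate 5 (not isolated)
Conditions: LiN(i-Pr)2, THF, −78 °C; then 4, −78 °C; AcOH quench
Reagents that add atoms: none
Why: Kinetic deprotonation at the α′ methylene (C8) gives the cross-conjugated enolate, whose aldol addition should occur on the face anti to the adjacent isopropenyl group and so set C8 trans to C7; the C9 carbinol mixture converges in step 5.

Step 4
Reactants: 6 (5R,6R)-6-[1-hydroxy-3-(methylsulfanyl)propyl]-2,3-dimethyl-5-(prop-1-en-2-yl)cyclohex-2-en-1-one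
Product: 7 6-[1-hydroxy-3-(methylsulfanyl)propyl]-1,2,3-trimethyl-5-(prop-1-en-2-yl)cyclohex-2-en-1-ol (C5/C6 trans as in 6; C1 and carbinol epimers)
Conditions: MeLi (3 equiv), THF/Et2O, −78 °C to −40 °C; H2O
Reagents that add atoms: methyllithium, [Li]C
Why: After deprotonation of the hydroxyl, 1,2-addition of MeLi to the enone carbonyl installs C2 and the tertiary allylic alcohol at C3; either C3 epimer serves because C3 becomes sp2 in step 7.

Step 5
Reactants: 7 6-[1-hydroxy-3-(methylsulfanyl)propyl]-1,2,3-trimethyl-5-(prop-1-en-2-yl)cyclohex-2-en-1-ol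
Product: 8 1-[2-hydroxy-2,3,4-trimethyl-6-(prop-1-en-2-yl)cyclohex-3-en-1-yl]-3-(methylsulfanyl)propan-1-one (acyl group trans to isopropenyl; carbinol epimers)
Conditions: Dess–Martin periodinane, NaHCO3, CH2Cl2, 0 °C
Reagents that add atoms: none
Why: Dess–Martin oxidation converts only the secondary alcohol into the C9 ketone under buffered non-basic conditions that should spare the thioether, the tertiary allylic alcohol and the retro-aldol-prone β-hydroxy ketone.

Step 6
Reactants: 8 1-[2-hydroxy-2,3,4-trimethyl-6-(prop-1-en-2-yl)cyclohex-3-en-1-yl]-3-(methylsulfanyl)propan-1-one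
Product: 10 1,2,3-trimethyl-6-{3-(methylsulfanyl)-1-[(triisopropylsilyl)oxy]prop-1-en-1-yl}-5-(prop-1-en-2-yl)cyclohex-2-en-1-ol (C9=C10 enol ether; free tertiary alcohol; E/Z mixture), via dilithium alkoxide enolate 9 (not isolated)
Conditions: LiN(i-Pr)2 (2.2 equiv), THF, −78 °C; then i-Pr3SiOTf (1.1 equiv), −78 °C; H2O
Reagents that add atoms: triisopropylsilyl trifluoromethanesulfonate, CC(C)[Si](OS(=O)(=O)C(F)(F)F)(C(C)C)C(C)C
Why: Kinetic enolization of the lithium aldolate at the unhindered C10 methylene and O-silylation of the enolate should give the C9=C10 enol ether regioselectively, the hindered tertiary lithium alkoxide not being silylated by the bulky triflate; holding the enolate at −78 °C should prevent β-elimination of methanethiolate from C1.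

Step 7
Reactants: 10 1,2,3-trimethyl-6-{3-(methylsulfanyl)-1-[(triisopropylsilyl)oxy]prop-1-en-1-yl}-5-(prop-1-en-2-yl)cyclohex-2-en-1-ol
Product: 13 3-{1-methyl-2-[(methylsulfanyl)methyl]-5-(prop-1-en-2-yl)-3-[(triisopropylsilyl)oxy]cyclohex-3-en-1-yl}butan-2-one (ring B with C8=C9 silyl enol ether and quaternary C5; C4 and C10 epimers), via potassium alkoxide 11 (not isolated), via potassium enolate 12 (not isolated)
Conditions: KH, 18-crown-6, THF, 0 °C to 40 °C; then H2O, 0 °C
Reagents that add atoms: none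
Why: KH gives alkoxide 11, whose C3 oxido group accelerates a [3,3]-sigmatropic shift of the 1,5-diene C5=C4–C3(O–)–C8–C9=C10 through a boat-like, bicyclo[2.2.2]octene-shaped transition state, so that C3–C8 breaks as C5–C10 forms and enolate 12 (C3/C4) appears beside the C8=C9 silyl enol ether, C10 now carrying only the CH2SMe group (C1). The closest known reaction type is the anionic oxy-Cope rearrangement of bridged bicyclic 3-oxido-1,5-dienes, which likewise pass through boat transition states, and the carbon topology is that of the Cope rearrangement of 4-vinylcyclohexene. Ring B (C5 to C10) closes as a six-membered carbocycle in the pericyclic mode, by suprafacial bonding of the diene termini C5 and C10 across the 1,4-positions of the carvone-derived ring, which opens at the same time. The quaternary centre C5 is set by chirality transfer from C8: the alkenyl arm can reach C5 only on the ring face it occupies, which step 3 placed anti to the C7 isopropenyl group, so the C5 methyl should end up trans to isopropenyl on ring B; C10 follows the enol ether geometry but is erased in step 8, and C4 is fixed in step 10. The step needs the concerted shift to outrun O-to-O silyl transfer and retro-aldol-type fragmentation, which the bulky triisopropylsilyl group and the hindered tertiary alkoxide should secure; of the 1,5-dienes present only this one carries the accelerating oxido group.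

Step 8
Reactants: 13 3-{1-methyl-2-[(methylsulfanyl)methyl]-5-(prop-1-en-2-yl)-3-[(triisopropylsilyl)oxy]cyclohex-3-en-1-yl}butan-2-one
Product: 15 3-{1-methyl-2-methylidene-5-(prop-1-en-2-yl)-3-[(triisopropylsilyl)oxy]cyclohex-3-en-1-yl}butan-2-one (2-silyloxy-1,3-diene C8=C9(OSi)–C10=C1H2; C4 epimers), via sulfoxide 14 (not isolated)
Conditions: NaIO4, MeOH/THF/H2O, 0 °C; then toluene, Et3N (cat.), 110 °C
Reagents that add atoms: none
Why: Chemoselective S-oxidation followed by thermal syn-elimination of the sulfoxide (the only β-hydrogen is the allylic C10–H) should give the exocyclic C10=C1 alkene with loss of methanesulfenic acid, removing the C10 stereocentre.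

Step 9
Reactants: 15 3-{1-methyl-2-methylidene-5-(prop-1-en-2-yl)-3-[(triisopropylsilyl)oxy]cyclohex-3-en-1-yl}butan-2-one
Product: 17 3-{1-methyl-2-methylidene-3-oxo-5-(prop-1-en-2-yl)-4-[(triisopropylsilyl)oxy]cyclohexyl}butan-2-one (8α-silyloxy 10(1)-en-9-one; C4 epimers), via silyloxy epoxide 16 (not isolated)
Conditions: mCPBA (1.05 equiv), NaHCO3, CH2Cl2, −20 °C to 0 °C
Reagents that add atoms: meta-chloroperoxybenzoic acid, O=C(OO)c1cccc(Cl)c1
Why: Rubottom oxidation: the electron-rich enol ether bond should be epoxidized faster than the isopropenyl group and from the α face, anti to the pseudo-axial C5 methyl (the isopropenyl group being pseudo-equatorial), and silyl migration on epoxide opening gives the 8α-silyloxy ketone.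

Step 10
Reactants: 17 3-{1-methyl-2-methylidene-3-oxo-5-(prop-1-en-2-yl)-4-[(triisopropylsilyl)oxy]cyclohexyl}butan-2-one
Product: 18 8α-[(triisopropylsilyl)oxy]-10αH-eremophil-11-ene-3,9-dione
Conditions: t-BuOK (0.2 equiv), t-BuOH/THF, 0 °C to rt
Reagents that add atoms: none
Why: Intramolecular Michael addition (6-endo-trig) of the methyl ketone enolate (C2) to the exocyclic enone carbon C1 closes ring A, after which C10 should be protonated to the trans ring fusion (H anti to the C5 methyl) and C4 should settle with its methyl equatorial; the C8–H, shielded by the triisopropylsilyloxy and isopropenyl groups, should exchange much more slowly with the substoichiometric base.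

Step 11
Reactants: 18 8α-[(triisopropylsilyl)oxy]-10αH-eremophil-11-ene-3,9-dione
Product: 19 8α-[(triisopropylsilyl)oxy]-10αH-eremophil-11-ene-3α,9α-diol
Conditions: Al(Oi-Pr)3 (0.5 equiv), i-PrOH/toluene, 90 °C, prolonged; acetone distilled off at the end
Reagents that add atoms: none
Why: Meerwein–Ponndorf–Verley reduction is reversible, so both carbinols should equilibrate to the equatorial 3α- and 9α-alcohols, whose axial epimers would each be syn-axial to the C5 methyl.

Step 12
Reactants: 20 hex-2-ynoic acid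
Product: 21 (Z)-hex-2-enoic acid
Conditions: H2 (1 atm), Pd/CaCO3 poisoned with Pb(OAc)2, quinoline, EtOAc, rt
Reagents that add atoms: none
Why: Lindlar semihydrogenation adds hydrogen syn to the alkyne and stops at the cis-alkene, fixing the Z geometry of both acyl groups.

Step 13
Reactants: 19 8α-[(triisopropylsilyl)oxy]-10αH-eremophil-11-ene-3α,9α-diol; 21 (Z)-hex-2-enoic acid (2.5 equiv)
Product: 23 8α-[(triisopropylsilyl)oxy]-10αH-eremophil-11-ene-3α,9α-diyl bis[(2Z)-hex-2-enoate], via mixed anhydride 22 (not isolated)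
Conditions: 21, 2,4,6-trichlorobenzoyl chloride, Et3N, THF, 0 °C; then 19, DMAP, toluene, rt
Reagents that add atoms: none
Why: Yamaguchi esterification acylates the two equatorial hydroxyls at C3 and C9 with retention at carbon while C8 stays blocked as its silyl ether; the mild base load is chosen to keep the Z-enoate from isomerizing.

Step 14
Reactants: 23 8α-[(triisopropylsilyl)oxy]-10αH-eremophil-11-ene-3α,9α-diyl bis[(2Z)-hex-2-enoate]
Product: 24 CNP0420276.1, 8α-hydroxy-10αH-eremophil-11-ene-3α,9α-diyl bis[(2Z)-hex-2-enoate]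
Conditions: HF·pyridine, pyridine/THF, 0 °C to rt
Reagents that add atoms: none
Why: Desilylation under buffered acidic fluoride conditions should free the axial C8 hydroxyl without acyl migration or Z to E isomerization.

Compound list

1 | (S)-(+)-carvone, (5S)-2-methyl-5-(prop-1-en-2-yl)cyclohex-2-en-1-one | CC1=CC[C@@H](CC1=O)C(C)=C | starting material
2 | (5S)-1,2-dimethyl-5-(prop-1-en-2-yl)cyclohex-2-en-1-ol, C1 epimers | CC1=CC[C@@H](CC1(C)O)C(C)=C | intermediate
3 | (5R)-2,3-dimethyl-5-(prop-1-en-2-yl)cyclohex-2-en-1-one | C=C(C)[C@@H]1CC(C)=C(C)C(=O)C1 | intermediate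
4 | methional, 3-(methylsulfanyl)propanal | CSCCC=O | starting material
5 | lithium cross-conjugated enolate of 3 (C3–O, C3=C8) | C=C(C)[C@@H]1CC(C)=C(C)C([O-])=C1.[Li+] | intermediate
6 | (5R,6R)-6-[1-hydroxy-3-(methylsulfanyl)propyl]-2,3-dimethyl-5-(prop-1-en-2-yl)cyclohex-2-en-1-one, side chain trans to isopropenyl, carbinol epimers | C=C(C)[C@@H]1CC(C)=C(C)C(=O)[C@H]1C(O)CCSC | intermediate
7 | 6-[1-hydroxy-3-(methylsulfanyl)propyl]-1,2,3-trimethyl-5-(prop-1-en-2-yl)cyclohex-2-en-1-ol, C5/C6 trans as in 6, C1 and carbinol epimers | C=C(C)[C@@H]1CC(C)=C(C)C(C)(O)[C@H]1C(O)CCSC | intermediate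
8 | 1-[2-hydroxy-2,3,4-trimethyl-6-(prop-1-en-2-yl)cyclohex-3-en-1-yl]-3-(methylsulfanyl)propan-1-one, acyl trans to isopropenyl, carbinol epimers | C=C(C)[C@@H]1CC(C)=C(C)C(C)(O)[C@H]1C(=O)CCSC | intermediate
9 | dilithium salt of 8: C3 alkoxide and C9=C10 enolate | C=C(C)[C@@H]1CC(C)=C(C)C(C)([O-])[C@H]1C([O-])=CCSC.[Li+].[Li+] | intermediate
10 | 1,2,3-trimethyl-6-{3-(methylsulfanyl)-1-[(triisopropylsilyl)oxy]prop-1-en-1-yl}-5-(prop-1-en-2-yl)cyclohex-2-en-1-ol, C5/C6 trans, C1 epimers, enol ether E/Z mixture | C=C(C)[C@@H]1CC(C)=C(C)C(C)(O)[C@H]1C(=CCSC)O[Si](C(C)C)(C(C)C)C(C)C | intermediate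
11 | potassium alkoxide of 10 | C=C(C)[C@@H]1CC(C)=C(C)C(C)([O-])[C@H]1C(=CCSC)O[Si](C(C)C)(C(C)C)C(C)C.[K+] | intermediate
12 | potassium C3/C4 enolate of 13 | C=C(C)[C@@H]1C[C@](C)(C(C)=C(C)[O-])C(CSC)C(O[Si](C(C)C)(C(C)C)C(C)C)=C1.[K+] | intermediate
13 | 3-{1-methyl-2-[(methylsulfanyl)methyl]-5-(prop-1-en-2-yl)-3-[(triisopropylsilyl)oxy]cyclohex-3-en-1-yl}butan-2-one; 1,2-seco skeleton: ring B with C8=C9 triisopropylsilyl enol ether, quaternary C5 bearing methyl (trans to the C7 isopropenyl) and the 3-oxobutan-2-yl chain (C4, C15, C3, C2), C10 bearing CH2SMe (C1), C4 and C10 epimers | C=C(C)[C@@H]1C[C@](C)(C(C)C(C)=O)C(CSC)C(O[Si](C(C)C)(C(C)C)C(C)C)=C1 | intermediate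
14 | S-oxide of 13 | C=C(C)[C@@H]1C[C@](C)(C(C)C(C)=O)C(CS(C)=O)C(O[Si](C(C)C)(C(C)C)C(C)C)=C1 | intermediate
15 | 3-{1-methyl-2-methylidene-5-(prop-1-en-2-yl)-3-[(triisopropylsilyl)oxy]cyclohex-3-en-1-yl}butan-2-one; as 13 but with exocyclic C10=C1H2 (2-silyloxy-1,3-diene), C4 epimers | C=C(C)[C@@H]1C[C@](C)(C(C)C(C)=O)C(=C)C(O[Si](C(C)C)(C(C)C)C(C)C)=C1 | intermediate
16 | 8α,9α-epoxide of 15 with the silyloxy group on C9 | C=C(C)[C@@H]1C[C@](C)(C(C)C(C)=O)C(=C)[C@]2(O[Si](C(C)C)(C(C)C)C(C)C)O[C@H]12 | intermediate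
17 | 3-{1-methyl-2-methylidene-3-oxo-5-(prop-1-en-2-yl)-4-[(triisopropylsilyl)oxy]cyclohexyl}butan-2-one; C9 ketone, C10=C1H2, 8α-triisopropylsilyloxy cis to the 7α-isopropenyl, C5 as in 13, C4 epimers | C=C(C)[C@@H]1C[C@](C)(C(C)C(C)=O)C(=C)C(=O)[C@@H]1O[Si](C(C)C)(C(C)C)C(C)C | intermediate
18 | 8α-[(triisopropylsilyl)oxy]-10αH-eremophil-11-ene-3,9-dione (4β,5β-dimethyl, 7βH, trans-fused) | C=C(C)[C@@H]1C[C@]2(C)[C@@H](C)C(=O)CC[C@H]2C(=O)[C@@H]1O[Si](C(C)C)(C(C)C)C(C)C | intermediate
19 | 8α-[(triisopropylsilyl)oxy]-10αH-eremophil-11-ene-3α,9α-diol | C=C(C)[C@@H]1C[C@]2(C)[C@@H](C)[C@H](O)CC[C@H]2[C@H](O)[C@@H]1O[Si](C(C)C)(C(C)C)C(C)C | intermediate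
20 | hex-2-ynoic acid | CCCC#CC(=O)O | starting material
21 | (Z)-hex-2-enoic acid | CCC/C=C\C(=O)O | intermediate
22 | (Z)-hex-2-enoic 2,4,6-trichlorobenzoic anhydride | CCC/C=C\C(=O)OC(=O)c1c(Cl)cc(Cl)cc1Cl | intermediate
23 | 8α-[(triisopropylsilyl)oxy]-10αH-eremophil-11-ene-3α,9α-diyl bis[(2Z)-hex-2-enoate] | C=C(C)[C@@H]1C[C@]2(C)[C@@H](C)[C@H](OC(=O)/C=C\CCC)CC[C@H]2[C@H](OC(=O)/C=C\CCC)[C@@H]1O[Si](C(C)C)(C(C)C)C(C)C | intermediate
24 | CNP0420276.1, 8α-hydroxy-10αH-eremophil-11-ene-3α,9α-diyl bis[(2Z)-hex-2-enoate] (4β,5β-dimethyl, 7βH) | C=C(C)[C@@H]1C[C@]2(C)[C@@H](C)[C@H](OC(=O)/C=C\CCC)CC[C@H]2[C@H](OC(=O)/C=C\CCC)[C@@H]1O | target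

Step count. Total: 14 steps. Longest linear sequence: 13 steps from 1 (steps 1–11, 13, 14); step 12 is a one-step side branch.

Steps most likely to fail

Step 7. The silyl group may move from the enol oxygen to the alkoxide, or the alkoxide may fragment in a retro-aldol sense and recombine without fidelity, so that the concerted shift and its chirality transfer are lost. The fallback sets out from 10 and removes the alkoxide altogether. Silylation of the tertiary hydroxyl (Me3SiOTf, 2,6-lutidine, CH2Cl2, −78 °C) would give the trimethylsilyl ether F1. Heating in degassed o-dichlorobenzene at about 200 °C should then effect the neutral silyloxy-Cope rearrangement to the bis(silyl enol ether) F2. K2CO3 in MeOH at 0 °C should cleave only the trimethylsilyl enol ether, and the route is rejoined at 13.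

Step 11. Equilibration at C3 may stay incomplete, leaving the kinetic axial alcohol, and the hot aluminium alkoxide may epimerize C8 or shift the silyl group. The fallback sets out from 18 and uses kinetic control plus inversion. NaBH4 with CeCl3 in MeOH at −78 °C should deliver hydride to C3 from the α face and to C9 anti to the axial C8–O bond, giving the 3β,9α-diol F3. One equivalent of mixed anhydride 22 with DMAP should acylate the equatorial 9α-hydroxyl to the mono-ester F4. A Mitsunobu reaction with acid 21 (PPh3, diisopropyl azodicarboxylate, toluene) would then install the C3 ester with inversion, and the route is rejoined at 23.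

Step 13. The Z-enoyl groups may isomerize to E through reversible conjugate addition of DMAP during the slow acylation of two hindered alcohols. The fallback sets out from 19 and builds the Z-alkenes after the ester bonds. Coupling with [bis(2,2,2-trifluoroethoxy)phosphoryl]acetic acid (DCC, DMAP cat., CH2Cl2) would give the bis(phosphonoacetate) F5. A twofold Still–Gennari olefination with butanal (KN(SiMe3)2, 18-crown-6, THF, −78 °C) should then form both Z-enoates, and the route is rejoined at 23.

Further compounds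

F1 | step 7 | O-trimethylsilyl ether of 10 at the tertiary C3 oxygen | C=C(C)[C@@H]1CC(C)=C(C)C(C)(O[Si](C)(C)C)[C@H]1C(=CCSC)O[Si](C(C)C)(C(C)C)C(C)C
F2 | step 7 | C3/C4 trimethylsilyl enol ether of 13 | C=C(C)[C@@H]1C[C@](C)(C(C)=C(C)O[Si](C)(C)C)C(CSC)C(O[Si](C(C)C)(C(C)C)C(C)C)=C1
F3 | step 11 | 8α-[(triisopropylsilyl)oxy]-10αH-eremophil-11-ene-3β,9α-diol | C=C(C)[C@@H]1C[C@]2(C)[C@@H](C)[C@@H](O)CC[C@H]2[C@H](O)[C@@H]1O[Si](C(C)C)(C(C)C)C(C)C
F4 | step 11 | 3β-hydroxy-8α-[(triisopropylsilyl)oxy]-10αH-eremophil-11-en-9α-yl (2Z)-hex-2-enoate | C=C(C)[C@@H]1C[C@]2(C)[C@@H](C)[C@@H](O)CC[C@H]2[C@H](OC(=O)/C=C\CCC)[C@@H]1O[Si](C(C)C)(C(C)C)C(C)C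
F5 | step 13 | 3α,9α-bis{[bis(2,2,2-trifluoroethoxy)phosphoryl]acetate} of 19 | C=C(C)[C@@H]1C[C@]2(C)[C@@H](C)[C@H](OC(=O)CP(=O)(OCC(F)(F)F)OCC(F)(F)F)CC[C@H]2[C@H](OC(=O)CP(=O)(OCC(F)(F)F)OCC(F)(F)F)[C@@H]1O[Si](C(C)C)(C(C)C)C(C)C
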